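Start from the small charge of the ash run and ask what doubling the second reagent does to one substrate molecule at its fork.

| flask | substrate | coupling partner | second reagent | temperature | remark | time |
|---|---|---|---|---|---|---|
| ash | 0.32 M | 0.50 equiv | 0.60 equiv | −15 °C | run made earlier |  |
| east | 0.32 M | 0.500 equiv | 1.20 equiv |  | at 0 °C until 1.5 min, from then on at −15 °C | 3.0 min |
| south-west | 0.32 M | 0.500 equiv | 1.20 equiv | −15 °C |  | 3.0 min |
| south | 0.32 M | 0.500 equiv | 1.20 equiv | 0 °C |  | 3.0 min |

ash run (percent of the substrate charged)

| time / s | target / % | side product A / % |
|---|---|---|
| 10.0 | 1.3 | 1.6 |
| 12.0 | 1.5 | 1.5 |
| 20.0 | 3.7 | 2.7 |

(scatter of a reading: 0.3 percentage points)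

1. the flask with the highest share of target in all that became target or side product A or over-reaction product B or side product B ("all alike" if they lie within 1.5 percentage points) (east / south-west / south / all alike)
2. share of target in all that became target or side product A or over-reaction product B or side product B, east
3. share of target in all that became target or side product A or over-reaction product B or side product B, south-west
4. share of target in all that became target or side product A or over-reaction product B or side product B, south

- the analysis behind the earlier runs scatters by 0.3 percentage points, standard deviation
- the earlier runs do not show what temperature does; that part of a forecast is a guess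
- the share counts what is present at the end, not what went on to other products

Assume that a substrate molecule goes towards target with coupling partner and to side product A with second reagent, each in step with its concentration. At the last ash reading, target over side product A stands at 1.37. Multiply these odds by c(second reagent)/c(coupling partner), both as charged, to get 1.64, the fork number, a selectivity factor read through the scatter. At the charges of south-west, which has the temperature of the ash run, it gives odds of 0.685, so target holds 40.7% of target and side product A together. Count that as a low figure, since the ash odds read 0.812 at the first reading, a rise that the scatter makes soft, and leave temperature a guess.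

The forecast, a separate judgement of the share asked, gives 56% for east, 60% for south-west and 52% for south; its south-west figure stands above this reckoning, which counts target and side product A. It names south-west, saying “the usual assumption is that cold is more selective”.

The flasks give 34.3% in east, 54.6% in south-west and 23.7% in south, so south-west stands highest.

    intermediate → side product B (k = 0.0240 s⁻¹, Ea = 68.0 kJ mol⁻¹)
    substrate + coupling partner → intermediate (k = 0.130 L mol⁻¹ s⁻¹, Ea = 36.0 kJ mol⁻¹)
    substrate + second reagent → side product A (k = 0.0330 L mol⁻¹ s⁻¹, Ea = 54.0 kJ mol⁻¹)
    second reagent + intermediate → target (k = 0.580 L mol⁻¹ s⁻¹, Ea = 46.0 kJ mol⁻¹)
    target → over-reaction product A (k = 1.60 × 10⁻⁵ s⁻¹, Ea = 93.0 kJ mol⁻¹)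
    target → over-reaction product B (k = 0.00440 s⁻¹, Ea = 88.0 kJ mol⁻¹)
    (constants at 0 °C)

Read south-west at 3.00 min: the odds are 1.45 and the fork number 3.49, twice the ash reading. Carried to the neighbour of south-west with 0.480 equiv of second reagent, it gives odds of 3.64, and that flask shows 2.95 at the end. In south, with the same charges as south-west but at 0 °C, the fork number falls to 1.18. Of the 31 percentage points gap between the shares of these flasks, warming the path from target to over-reaction product B accounts for 17 points, the largest single effect though not the main reason, and at the end that product stands at 17.7% in south against 1.87% in south-west.

The data were generated by integration for substances that don't exist.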